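**Plan**
- Numbering the chain from the ester carbonyl (C1), the retrosynthesis cuts C19=C20 (bromo-olefination), then C10–C11 (Sonogashira), then C9≡C10 (alkyne homologation of a C9 aldehyde), and takes the C1 ester back to a terminal alkene C1=C2.
- Enabling feature: C5 with its neighbours C4, C3, C2 on one side and C6 on the other can be closed to a five-membered carbocycle by an extra C2=C6 double bond that the target does not contain. Metathesis of a cyclopentenyl butenyl ether opens this temporary ring (C2=C6 broken, C1=C2 made) while C6 joins C7, giving the oxolane ring (O, C5–C8) as a 2,5-dihydrofuran.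
- The O–C8 bond is cut last, back to (R)-cyclopent-2-en-1-ol and an achiral (E)-4-(benzyloxy)but-2-enyl carbonate.
- Forward: etherification, exchange of the carbocycle for the dihydrofuran, oxidation of C1 to the ester, saturation of the ring, C9 to the alkyne, attachment of the C11–C19 iododienal made from hept-6-yn-1-ol, final olefination.
- Stereochemistry: C5 from a CBS reduction, C8 from the iridium–phosphoramidite catalyst, both carried unchanged through the metathesis to the 2,5-trans ring. C11=C12 (E) comes from syn hydrozirconation, C17=C18 (E) from a stabilised ylide, C19=C20 (Z) from the bromomethylene ylide.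

Key step: step 7

Assumption: in step 6 the ligand L is O,O'-[(S)-1,1'-binaphthyl-2,2'-diyl] N,N-bis[(S)-1-phenylethyl]phosphoramidite, taken to be the antipode that gives S at C8 (the usual sense of this catalyst family for substituents that outrank vinyl). The trans ring relation would be confirmed on 13 or 20 by NOE, and the antipodal ligand used if it proved otherwise.

Step 1
Reactants: 1 2-bromocyclopent-2-en-1-one
Product: 2 (1R)-2-bromocyclopent-2-en-1-ol
Conditions: (S)-2-methyl-CBS-oxazaborolidine (15 mol %), BH3·SMe2 (0.7 equiv), THF, −20 °C; MeOH, then aqueous work-up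
Reagents that add atoms: none
Why: Corey–Bakshi–Shibata reduction, in which the α-bromo substituent makes the vinyl side the large group so that the (S)-oxazaborolidine–borane complex delivers hydride to one carbonyl face and sets the future C5 as R, α-bromo enones being among the best substrates for this catalyst.

Step 2
Reactants: 2 (1R)-2-bromocyclopent-2-en-1-ol
Product: 4 (1R)-cyclopent-2-en-1-ol, via dilithio species 3 (not isolated)
Conditions: t-BuLi (3.2 equiv), Et2O, −78 °C; then H2O, −78 °C to rt; product kept as a titrated Et2O/THF solution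
Reagents that add atoms: none
Why: Lithium–halogen exchange on the lithium alkoxide followed by protonation replaces Br by H without touching the carbinol centre (one equivalent of t-BuLi takes the O–H, one performs the exchange, one destroys the t-BuBr formed), and the volatile alcohol is not concentrated to dryness.

Step 3
Reactants: 5 but-2-yne-1,4-diol
Product: 6 4-(benzyloxy)but-2-yn-1-ol
Conditions: BnBr (1.1 equiv), Ag2O (1.5 equiv), CH2Cl2, rt
Reagents that add atoms: benzyl bromide, BrCc1ccccc1
Why: Ag2O-mediated Williamson monobenzylation of a symmetrical diol, a method known to stop selectively at the monoether.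

Step 4
Reactants: 6 4-(benzyloxy)but-2-yn-1-ol
Product: 8 (2E)-4-(benzyloxy)but-2-en-1-ol, via alkenylaluminate 7 (not isolated)
Conditions: LiAlH4 (1.5 equiv), THF, 0 °C; then H2O, aq. NaOH
Reagents that add atoms: none
Why: Hydroxyl-directed trans-hydroalumination of the propargylic alcohol gives the cyclic alkenylaluminate, whose protonolysis with retention affords only the E-alkene, while the low temperature avoids elimination of benzyloxide to the allene.

Step 5
Reactants: 8 (2E)-4-(benzyloxy)but-2-en-1-ol
Product: 9 tert-butyl (2E)-4-(benzyloxy)but-2-en-1-yl carbonate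
Conditions: Boc2O (1.2 equiv), Bu4NHSO4 (5 mol %), 30 % aq. NaOH, CH2Cl2, 0 °C to rt
Reagents that add atoms: di-tert-butyl dicarbonate, CC(C)(C)OC(=O)OC(=O)OC(C)(C)C
Why: Phase-transfer acylation of the allylic alcohol gives the tert-butyl carbonate, chosen over the methyl carbonate because ionisation releases non-nucleophilic tert-butoxide, which cannot compete with the cyclopentenyl alkoxide in step 6.

Step 6
Reactants: 4 (1R)-cyclopent-2-en-1-ol; 9 tert-butyl (2E)-4-(benzyloxy)but-2-en-1-yl carbonate
Product: 12 ({[(2S)-2-{[(1R)-cyclopent-2-en-1-yl]oxy}but-3-en-1-yl]oxy}methyl)benzene, via lithium alkoxide 10 (not isolated), via copper alkoxide 11 (not isolated)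
Conditions: 4 (1.5 equiv), n-BuLi, THF, 0 °C; CuI, rt; then 9, [Ir(cod)Cl]2 (2 mol %), L (4 mol %, preactivated with n-PrNH2), THF, rt; aq. NH4Cl work-up
Reagents that add atoms: none
Why: Iridium-catalysed asymmetric allylic etherification, in which the cyclometallated iridium phosphoramidite ionises the carbonate to an allyl complex that the soft monovalent copper alkoxide attacks at the substituted terminus (branched product), the ligand fixing the face so that C8 is set as S independently of the remote C5 centre, as is known for copper alkoxides of secondary allylic alcohols.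

Step 7
Reactants: 12 ({[(2S)-2-{[(1R)-cyclopent-2-en-1-yl]oxy}but-3-en-1-yl]oxy}methyl)benzene
Product: 13 (2S,5R)-2-[(benzyloxy)methyl]-5-(but-3-en-1-yl)-2,5-dihydrofuran
Conditions: second-generation Grubbs catalyst (H2IMes)(PCy3)Cl2Ru=CHPh (5 mol %), ethylene (1 atm), CH2Cl2 (0.01 M), rt to 40 °C
Reagents that add atoms: ethylene, C=C (its methylene becomes C1; the vinyl CH2 of 12 leaves as ethylene, so the step is a net isomerisation)
Why: Metathesis of the catalyst with the terminal vinyl group places ruthenium on C7; intramolecular [2+2] cycloaddition of this carbene to the cyclopentene C2=C6 bond and cycloreversion of the ruthenacyclobutane make C6=C7 inside the new oxacycle and move the carbene to C2, where ethylene releases it as the C1=C2 vinyl group (starting instead by ring opening at the cyclopentene and ending by ring closure leads to the same product). The closest known reaction type is ring-rearrangement metathesis (ring-opening/ring-closing metathesis) of cycloalkenyl allyl ethers and amines to dihydrofurans and dihydropyrroles. The oxolane ring is closed as a 2,5-dihydrofuran by ring-closing metathesis onto C6, a five-membered closure preferred over the seven-membered oxepine that closure onto C2 would give. No stereocentre is formed or touched, since only C=C bonds are exchanged, so C5 and C8 keep their configurations and the 2,5-trans relation follows from 12. The step needs rearrangement within one molecule to win over oligomerisation and needs the equilibrium to be drawn to the heterocycle; high dilution, the ethylene atmosphere (which caps C2 and suppresses cross-metathesis of the new terminal alkene) and the loss of cyclopentene strain should secure this.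

Step 8
Reactants: 13 (2S,5R)-2-[(benzyloxy)methyl]-5-(but-3-en-1-yl)-2,5-dihydrofuran
Product: 15 4-[(2R,5S)-5-[(benzyloxy)methyl]-2,5-dihydrofuran-2-yl]butan-1-ol, via B-alkyl-9-BBN 14 (not isolated)
Conditions: 9-BBN (1.3 equiv), THF, 0 °C to rt; then 3 M NaOH, 30 % H2O2, 0 °C
Reagents that add atoms: hydrogen peroxide, OO
Why: Brown hydroboration–oxidation, in which 9-BBN adds anti-Markovnikov to the monosubstituted terminal alkene far faster than to the cis-disubstituted ring alkene flanked by two oxygenated carbons, and alkaline peroxide oxidises the C–B bond to the primary alcohol at C1.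

Step 9
Reactants: 15 4-[(2R,5S)-5-[(benzyloxy)methyl]-2,5-dihydrofuran-2-yl]butan-1-ol
Product: 17 4-[(2R,5S)-5-[(benzyloxy)methyl]-2,5-dihydrofuran-2-yl]butanoic acid, via aldehyde 16 (not isolated)
Conditions: TEMPO (20 mol %), PhI(OAc)2 (2.5 equiv), MeCN/H2O 1:1, rt
Reagents that add atoms: water, O
Why: Oxoammonium (TEMPO/PhI(OAc)2) oxidation in aqueous acetonitrile takes the primary alcohol through the aldehyde hydrate to the carboxylic acid without affecting the ring alkene or the benzyl ether.

Step 10
Reactants: 17 4-[(2R,5S)-5-[(benzyloxy)methyl]-2,5-dihydrofuran-2-yl]butanoic acid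
Product: 18 methyl 4-[(2R,5S)-5-[(benzyloxy)methyl]-2,5-dihydrofuran-2-yl]butanoate
Conditions: MeI (1.5 equiv), K2CO3 (1.5 equiv), DMF, rt
Reagents that add atoms: iodomethane, CI
Why: SN2 alkylation of the potassium carboxylate gives the methyl ester under non-acidic conditions that leave the bis-allylic ether ring untouched.

Step 11
Reactants: 18 methyl 4-[(2R,5S)-5-[(benzyloxy)methyl]-2,5-dihydrofuran-2-yl]butanoate
Product: 20 methyl 4-[(2R,5S)-5-(hydroxymethyl)oxolan-2-yl]butanoate, via saturated benzyl ether 19 (not isolated)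
Conditions: H2 (1 atm), PtO2 (5 mol %), EtOAc, rt; then Pd(OH)2/C (10 wt %), MeOH, H2 (1 atm), rt
Reagents that add atoms: none
Why: Catalytic hydrogenation followed by hydrogenolysis, in which platinum saturates C6=C7 with little double-bond migration (migration to the enol ether could epimerise C5 or C8) and Pd(OH)2/C then cleaves the benzyl ether, so the 2,5-trans oxolane with a free C9 alcohol results with both stereocentres intact.

Step 12
Reactants: 20 methyl 4-[(2R,5S)-5-(hydroxymethyl)oxolan-2-yl]butanoate
Product: 21 methyl 4-[(2R,5S)-5-formyloxolan-2-yl]butanoate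
Conditions: Dess–Martin periodinane (1.3 equiv), CH2Cl2, 0 °C to rt; used at once
Reagents that add atoms: none
Why: Dess–Martin oxidation gives the α-alkoxy aldehyde under near-neutral conditions at low temperature, which limits epimerisation at C8.

Step 13
Reactants: 21 methyl 4-[(2R,5S)-5-formyloxolan-2-yl]butanoate
Product: 22 methyl 4-[(2R,5S)-5-ethynyloxolan-2-yl]butanoate
Conditions: dimethyl (1-diazo-2-oxopropyl)phosphonate (1.5 equiv), K2CO3 (2 equiv), MeOH, 0 °C to rt
Reagents that add atoms: dimethyl (1-diazo-2-oxopropyl)phosphonate, CC(=O)C(=[N+]=[N-])P(=O)(OC)OC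
Why: Seyferth–Gilbert homologation in the Ohira–Bestmann variant, in which the diazomethylphosphonate anion freed by methanolysis adds to the aldehyde and loss of phosphate and N2 with 1,2-hydrogen shift gives the terminal alkyne C9≡C10 under conditions mild enough to keep C8, while methanol matches the methyl ester.

Step 14
Reactants: 23 hept-6-yn-1-ol
Product: 25 (6E)-7-iodohept-6-en-1-ol, via alkenylzirconocene 24 (not isolated)
Conditions: Cp2Zr(H)Cl (2.3 equiv), THF, rt, dark; then I2 (1.2 equiv), 0 °C
Reagents that add atoms: iodine, II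
Why: Schwartz hydrozirconation adds Zr–H syn with zirconium on the terminal carbon (the first equivalent is consumed by the hydroxyl), and iodinolysis of the C–Zr bond with retention gives the E-iodoalkene C11=C12.

Step 15
Reactants: 25 (6E)-7-iodohept-6-en-1-ol
Product: 26 (6E)-7-iodohept-6-enal
Conditions: Dess–Martin periodinane (1.2 equiv), CH2Cl2, 0 °C to rt
Reagents that add atoms: none
Why: Dess–Martin oxidation of the primary alcohol to the aldehyde (C17), the alkenyl iodide being inert.

Step 16
Reactants: 26 (6E)-7-iodohept-6-enal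
Product: 27 (2E,8E)-9-iodonona-2,8-dienal
Conditions: Ph3P=CHCHO (1.3 equiv), toluene, 80 °C
Reagents that add atoms: (triphenylphosphoranylidene)acetaldehyde, O=CC=P(c1ccccc1)(c1ccccc1)c1ccccc1
Why: Wittig reaction with the stabilised formylmethylene ylide gives the E-enal (C17=C18), and the conjugated product is much less electrophilic than the aliphatic aldehyde, which limits a second homologation.

Step 17
Reactants: 22 methyl 4-[(2R,5S)-5-ethynyloxolan-2-yl]butanoate; 27 (2E,8E)-9-iodonona-2,8-dienal
Product: 28 methyl 4-[(2R,5S)-5-[(3E,9E)-11-oxoundeca-3,9-dien-1-yn-1-yl]oxolan-2-yl]butanoate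
Conditions: PdCl2(PPh3)2 (5 mol %), CuI (10 mol %), Et3N, THF, rt, degassed
Reagents that add atoms: none
Why: Sonogashira coupling, in which oxidative addition of the E-alkenyl iodide to zerovalent palladium, transmetallation from the copper acetylide of 22 and reductive elimination form C10–C11 with retention of alkene geometry, while ester, enal and the propargylic centre C8 are untouched at room temperature.

Step 18
Reactants: 28 methyl 4-[(2R,5S)-5-[(3E,9E)-11-oxoundeca-3,9-dien-1-yn-1-yl]oxolan-2-yl]butanoate
Product: 29 methyl 4-[(2R,5S)-5-[(3E,9E,11Z)-12-bromododeca-3,9,11-trien-1-yn-1-yl]oxolan-2-yl]butanoate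
Conditions: (bromomethyl)triphenylphosphonium bromide (1.5 equiv), KOtBu (1.4 equiv), THF, −78 °C; then 28, −78 to −40 °C, dark
Reagents that add atoms: (bromomethyl)triphenylphosphonium bromide, BrC[P+](c1ccccc1)(c1ccccc1)c1ccccc1.[Br-]
Why: Wittig reaction of the non-stabilised bromomethylene ylide, which at low temperature gives the Z-bromoalkene (C19=C20) through kinetically controlled cis-oxaphosphetane formation, a slight deficit of base relative to the phosphonium salt avoiding dehydrobromination of the product.

**Compound list**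
1 | 2-bromocyclopent-2-en-1-one | O=C1CCC=C1Br | starting material
2 | (1R)-2-bromocyclopent-2-en-1-ol | O[C@H]1C(Br)=CCC1 | intermediate
3 | lithium (1R)-2-lithiocyclopent-2-en-1-olate | [Li]O[C@H]1C([Li])=CCC1 | intermediate (not isolated)
4 | (1R)-cyclopent-2-en-1-ol | O[C@H]1C=CCC1 | intermediate
5 | but-2-yne-1,4-diol | OCC#CCO | starting material
6 | 4-(benzyloxy)but-2-yn-1-ol | OCC#CCOCc1ccccc1 | intermediate
7 | lithium 3-[(benzyloxy)methyl]-2,2-dihydrido-2,5-dihydro-1,2-oxaaluminol-2-uide (cyclic alkenylaluminate, Al on the carbon bearing CH2OBn) | [Li+].[AlH2-]1OCC=C1COCc1ccccc1 | intermediate (not isolated)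
8 | (2E)-4-(benzyloxy)but-2-en-1-ol | OC/C=C/COCc1ccccc1 | intermediate
9 | tert-butyl (2E)-4-(benzyloxy)but-2-en-1-yl carbonate | CC(C)(C)OC(=O)OC/C=C/COCc1ccccc1 | intermediate
10 | lithium (1R)-cyclopent-2-en-1-olate | [Li]O[C@H]1C=CCC1 | intermediate (not isolated)
11 | monovalent copper (1R)-cyclopent-2-en-1-olate, CuOR | [Cu]O[C@H]1C=CCC1 | intermediate (not isolated)
12 | ({[(2S)-2-{[(1R)-cyclopent-2-en-1-yl]oxy}but-3-en-1-yl]oxy}methyl)benzene | C=C[C@@H](COCc1ccccc1)O[C@H]1C=CCC1 | intermediate
13 | (2S,5R)-2-[(benzyloxy)methyl]-5-(but-3-en-1-yl)-2,5-dihydrofuran (2,5-trans) | C=CCC[C@@H]1C=C[C@@H](COCc2ccccc2)O1 | intermediate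
14 | 9-{4-[(2R,5S)-5-[(benzyloxy)methyl]-2,5-dihydrofuran-2-yl]butyl}-9-borabicyclo[3.3.1]nonane | C(CCC[C@@H]1C=C[C@@H](COCc2ccccc2)O1)B1C2CCCC1CCC2 | intermediate (not isolated)
15 | 4-[(2R,5S)-5-[(benzyloxy)methyl]-2,5-dihydrofuran-2-yl]butan-1-ol | OCCCC[C@@H]1C=C[C@@H](COCc2ccccc2)O1 | intermediate
16 | 4-[(2R,5S)-5-[(benzyloxy)methyl]-2,5-dihydrofuran-2-yl]butanal | O=CCCC[C@@H]1C=C[C@@H](COCc2ccccc2)O1 | intermediate (not isolated)
17 | 4-[(2R,5S)-5-[(benzyloxy)methyl]-2,5-dihydrofuran-2-yl]butanoic acid | OC(=O)CCC[C@@H]1C=C[C@@H](COCc2ccccc2)O1 | intermediate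
18 | methyl 4-[(2R,5S)-5-[(benzyloxy)methyl]-2,5-dihydrofuran-2-yl]butanoate | COC(=O)CCC[C@@H]1C=C[C@@H](COCc2ccccc2)O1 | intermediate
19 | methyl 4-[(2R,5S)-5-[(benzyloxy)methyl]oxolan-2-yl]butanoate | COC(=O)CCC[C@@H]1CC[C@@H](COCc2ccccc2)O1 | intermediate (not isolated)
20 | methyl 4-[(2R,5S)-5-(hydroxymethyl)oxolan-2-yl]butanoate | COC(=O)CCC[C@@H]1CC[C@@H](CO)O1 | intermediate
21 | methyl 4-[(2R,5S)-5-formyloxolan-2-yl]butanoate | COC(=O)CCC[C@@H]1CC[C@@H](C=O)O1 | intermediate
22 | methyl 4-[(2R,5S)-5-ethynyloxolan-2-yl]butanoate | COC(=O)CCC[C@@H]1CC[C@@H](C#C)O1 | intermediate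
23 | hept-6-yn-1-ol | OCCCCCC#C | starting material
24 | [(1E)-7-{[chlorobis(cyclopentadienyl)zirconio]oxy}hept-1-en-1-yl]chlorobis(cyclopentadienyl)zirconium (Cp rings written σ-bonded) | Cl[Zr](C1C=CC=C1)(C1C=CC=C1)/C=C/CCCCCO[Zr](Cl)(C1C=CC=C1)C1C=CC=C1 | intermediate (not isolated)
25 | (6E)-7-iodohept-6-en-1-ol | OCCCCC/C=C/I | intermediate
26 | (6E)-7-iodohept-6-enal | O=CCCCC/C=C/I | intermediate
27 | (2E,8E)-9-iodonona-2,8-dienal | O=C/C=C/CCCC/C=C/I | intermediate
28 | methyl 4-[(2R,5S)-5-[(3E,9E)-11-oxoundeca-3,9-dien-1-yn-1-yl]oxolan-2-yl]butanoate | COC(=O)CCC[C@@H]1CC[C@@H](C#C/C=C/CCCC/C=C/C=O)O1 | intermediate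
29 | methyl 4-[(2R,5S)-5-[(3E,9E,11Z)-12-bromododeca-3,9,11-trien-1-yn-1-yl]oxolan-2-yl]butanoate | COC(=O)CCC[C@@H]1CC[C@@H](C#C/C=C/CCCC/C=C/C=C\Br)O1 | target

**Step count**
Total: 18 steps. Longest linear sequence: 13 steps (steps 3–13, 17, 18, from but-2-yne-1,4-diol).

**Steps most likely to fail**

Step 7. The liberated terminal alkene may enter cross-metathesis and give oligomers, or the ring exchange may stall at an equilibrium mixture. The fallback replaces the ring rearrangement by an ordinary diene ring-closing metathesis that forms the same C6=C7 bond; it sets out from 9 and returns at 15. Commercial 5-[(tert-butyldimethylsilyl)oxy]pentan-1-ol is oxidised (SO3·pyridine, DMSO, Et3N) to 5-[(tert-butyldimethylsilyl)oxy]pentanal F4, and vinylmagnesium bromide gives racemic 7-[(tert-butyldimethylsilyl)oxy]hept-1-en-3-ol F5. Sharpless kinetic resolution (Ti(OiPr)4, L-(+)-DIPT, t-BuOOH, 4 Å sieves, CH2Cl2, −20 °C) should consume the S enantiomer and leave (3R)-7-[(tert-butyldimethylsilyl)oxy]hept-1-en-3-ol F6. Its lithium alkoxide F7 and monovalent copper alkoxide F8 are formed and coupled with 9 exactly as in step 6 to give the diene ether tert-butyl({[(5R)-5-{[(2S)-1-(benzyloxy)but-3-en-2-yl]oxy}hept-6-en-1-yl]oxy})dimethylsilane F9. Ring-closing metathesis (second-generation Grubbs catalyst, CH2Cl2, 40 °C) should give tert-butyl({4-[(2R,5S)-5-[(benzyloxy)methyl]-2,5-dihydrofuran-2-yl]butoxy})dimethylsilane F10, and Bu4NF in THF frees the alcohol 15.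

Step 6. The oxygen-substituted allyl unit may erode branched selectivity and catalyst control over C8. The fallback forms the ether from the other side, taking C8 from the chiral pool and setting C5 by a palladium catalyst; it sets out from 4 and returns at 12. Alcohol 4 is converted with methyl chloroformate and pyridine into (1R)-cyclopent-2-en-1-yl methyl carbonate F1 (ionisation erases this centre, so racemic material would serve equally). Commercial (S)-benzyl glycidyl ether is opened with dimethylsulfonium methylide (Me3SI, n-BuLi, THF, −10 °C) to (2S)-1-(benzyloxy)but-3-en-2-ol F2, which Et2Zn (0.5 equiv) converts into zinc bis[(2S)-1-(benzyloxy)but-3-en-2-olate] F3. Palladium-catalysed asymmetric allylic etherification of F1 with F3 (Pd2(dba)3·CHCl3, the enantiomer of the DACH-phenyl Trost ligand that places R at C5, THF, rt) proceeds through the symmetric cyclopentenyl π-allyl complex and should give 12.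

Step 18. The Z-selectivity of the bromo-ylide olefination may erode on the conjugated aldehyde, and base may strip HBr from the Z-bromodiene. The fallback sets the geometry by a stereoselective reduction instead; it sets out from 28 and ends at 29. Dibromo-olefination of 28 (CBr4, PPh3, CH2Cl2, 0 °C) gives methyl 4-[(2R,5S)-5-[(3E,9E)-12,12-dibromododeca-3,9,11-trien-1-yn-1-yl]oxolan-2-yl]butanoate F11. Palladium-catalysed hydrogenolysis with Bu3SnH (Pd(PPh3)4, toluene, rt) removes the bromine trans to the diene chain, where oxidative addition is fastest and well ahead of hydrostannation of the internal alkyne, leaving the (11Z)-bromide 29.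

**Further compounds**
F1 | step 6 | (1R)-cyclopent-2-en-1-yl methyl carbonate | COC(=O)O[C@H]1C=CCC1
F2 | step 6 | (2S)-1-(benzyloxy)but-3-en-2-ol | C=C[C@@H](COCc1ccccc1)O
F3 | step 6 | zinc bis[(2S)-1-(benzyloxy)but-3-en-2-olate] | C=C[C@@H](COCc1ccccc1)O[Zn]O[C@H](COCc1ccccc1)C=C
F4 | step 7 | 5-[(tert-butyldimethylsilyl)oxy]pentanal | CC(C)(C)[Si](C)(C)OCCCCC=O
F5 | step 7 | rac-7-[(tert-butyldimethylsilyl)oxy]hept-1-en-3-ol | C=CC(O)CCCCO[Si](C)(C)C(C)(C)C
F6 | step 7 | (3R)-7-[(tert-butyldimethylsilyl)oxy]hept-1-en-3-ol | C=C[C@H](O)CCCCO[Si](C)(C)C(C)(C)C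
F7 | step 7 | lithium (3R)-7-[(tert-butyldimethylsilyl)oxy]hept-1-en-3-olate | [Li]O[C@@H](C=C)CCCCO[Si](C)(C)C(C)(C)C
F8 | step 7 | monovalent copper (3R)-7-[(tert-butyldimethylsilyl)oxy]hept-1-en-3-olate | [Cu]O[C@@H](C=C)CCCCO[Si](C)(C)C(C)(C)C
F9 | step 7 | tert-butyl({[(5R)-5-{[(2S)-1-(benzyloxy)but-3-en-2-yl]oxy}hept-6-en-1-yl]oxy})dimethylsilane | C=C[C@@H](COCc1ccccc1)O[C@H](CCCCO[Si](C)(C)C(C)(C)C)C=C
F10 | step 7 | tert-butyl({4-[(2R,5S)-5-[(benzyloxy)methyl]-2,5-dihydrofuran-2-yl]butoxy})dimethylsilane | CC(C)(C)[Si](C)(C)OCCCC[C@@H]1C=C[C@@H](COCc2ccccc2)O1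
F11 | step 18 | methyl 4-[(2R,5S)-5-[(3E,9E)-12,12-dibromododeca-3,9,11-trien-1-yn-1-yl]oxolan-2-yl]butanoate | COC(=O)CCC[C@@H]1CC[C@@H](C#C/C=C/CCCC/C=C/C=C(Br)Br)O1
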